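**Strategy.** In labdane numbering, ring A is closed on a preformed ring B. The quaternary C10 lies α to a C9 ketone (the later C8=C9 alkene carbon) and vinylogous to the C19 ester through C5 and C4, while C1 is an unhindered methylene. A monocyclic 2-methylcyclohex-2-enone carrying a CH(CO2Me)(CH2)3Br chain on C5 is therefore deprotonated at C4 to an extended dienolate, which a chiral phase-transfer cation steers to alkylate at C10 (6-exo-tet). This forges C1–C10 and the quaternary stereocentre in one operation. The resulting C4=C5 enoate lets reductive methylation set C5 and C4 from C10, and the C9 ketone becomes the enol triflate for side-chain coupling.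

Key step: step 2

Remark: the target is read as (4S,5R,10S)-15-acetoxylabda-8,13E-dien-19-oic acid (trans-decalin, axial C19 acid cis to the C10 methyl), and labdane atom numbers are used throughout.

Assumption: step 2 is written for the catalyst pseudoenantiomer that delivers the (S) quaternary centre.

**Step 1**
Reactants: 1 3-ethoxy-2-methylcyclohex-2-en-1-one; 2 methyl 5-bromopentanoate
Product: 4 methyl 5-bromo-2-(2-methyl-3-oxocyclohex-1-en-1-yl)pentanoate (racemic), via tertiary carbinol adduct 3 (not isolated)
Conditions: LiN(iPr)2 (LDA), THF, −78 °C, add 2, then 1, −78 °C; quench with 2 M HCl at −78 °C, then rt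
Reagents that add atoms: water, O
Why: Stork–Danheiser sequence in which the lithium ester enolate adds 1,2 to the vinylogous ester carbonyl and aqueous acid hydrolyses the enol ether and dehydrates the carbinol with carbonyl transposition; the cold quench preserves the primary bromide, and the racemic C4 centre is erased in step 2.

**Step 2**
Reactants: 4 methyl 5-bromo-2-(2-methyl-3-oxocyclohex-1-en-1-yl)pentanoate
Product: 5 methyl (4aS)-4a-methyl-5-oxo-2,3,4,4a,5,6,7,8-octahydronaphthalene-1-carboxylate
Conditions: N-(9-anthracenylmethyl)-O-allylcinchoninium or -cinchonidinium bromide (10 mol %, one pseudoenantiomer, chosen for 4aS), Cs2CO3 (solid), toluene, −20 °C, high dilution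
Reagents that add atoms: none
Why: Proposed new method: solid Cs2CO3 removes the C4–H (α to the ester and vinylogous to the C9 ketone), the chiral ammonium cation carries the planar O–C9=C10–C5=C4–CO2Me dienolate into toluene as a tight ion pair, and C10 displaces bromide from C1 in an intramolecular SN2 step that leaves the C4=C5 double bond conjugated to the ester. The closest known reaction types are asymmetric phase-transfer α-alkylation of cyclic ketone and β-keto ester enolates to quaternary carbons and the racemic α-alkylation of 3-(haloalkyl)cyclohexenone dienolates. Ring A closes in the 6-exo-tet mode with the enolate double bond exocyclic to the new ring. C10 is the only stereocentre formed and its configuration is set by the catalyst, whose anthracenylmethyl and quinoline walls should leave one face of the ion-paired dienolate open. The step needs C10- over C4- or O-alkylation, which the tether secures because C4 attack would give a cyclobutane and attack by the ketone oxygen an eight-membered ring, and it needs the catalysed path to outrun racemic background cyclisation, which the insoluble base, non-polar solvent and low temperature should favour.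

**Step 3**
Reactants: 5 methyl (4aS)-4a-methyl-5-oxo-2,3,4,4a,5,6,7,8-octahydronaphthalene-1-carboxylate
Product: 6 ethylene ketal of 5, methyl (4'aS)-4'a-methyl-3',4',4'a,6',7',8'-hexahydro-2'H-spiro[1,3-dioxolane-2,5'-naphthalene]-1'-carboxylate
Conditions: ethylene glycol, p-TsOH (cat.), benzene, reflux, Dean–Stark
Reagents that add atoms: ethylene glycol, OCCO
Why: Acid-catalysed ketalisation masks the C9 ketone against the dissolving-metal step; the quaternary C10 cannot epimerise and the tetrasubstituted enoate is inert.

**Step 4**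
Reactants: 6 ethylene ketal of 5
Product: 8 methyl (1S,4aS,8aR)-1,4a-dimethyl-5-oxodecahydronaphthalene-1-carboxylate, via C-methylated dioxolane ester 7 (not isolated)
Conditions: Li, NH3(l)/THF, t-BuOH (1 equiv), −78 °C; MeI, −78 to −33 °C; then 2 M HCl, THF, rt
Reagents that add atoms: iodomethane, CI; water, O
Why: Dissolving-metal reductive alkylation of the α,β-unsaturated ester, in which protonation of the β-carbon C5 should give the trans-fused decalin (H anti to the C10 methyl) and the exocyclic ester enolate is methylated from the equatorial α face away from the axial C10 methyl, placing CO2Me axial (4S); the acidic work-up hydrolyses the dioxolane.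

**Step 5**
Reactants: 8 methyl (1S,4aS,8aR)-1,4a-dimethyl-5-oxodecahydronaphthalene-1-carboxylate
Product: 9 methyl (1S,4aS,8aR)-1,4a,6-trimethyl-5-oxodecahydronaphthalene-1-carboxylate (mixture of C6 epimers, labdane C8)
Conditions: LiN(iPr)2, THF, −78 °C; MeI, −78 to 0 °C
Reagents that add atoms: iodomethane, CI
Why: Kinetic enolate alkylation at C8, the only carbon with acidic hydrogens (C10 is quaternary and the ester has no α-H); the C8 configuration is irrelevant because C8 becomes sp2 in step 6, and the methylation is placed after step 4 so that no enoate γ-hydrogens compete.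

**Step 6**
Reactants: 9 methyl (1S,4aS,8aR)-1,4a,6-trimethyl-5-oxodecahydronaphthalene-1-carboxylate
Product: 10 methyl (1S,4aS,8aR)-1,4a,6-trimethyl-5-(trifluoromethylsulfonyloxy)-1,2,3,4,4a,7,8,8a-octahydronaphthalene-1-carboxylate
Conditions: KN(SiMe3)2, THF, −78 °C; PhNTf2, −78 °C to rt; aqueous work-up
Reagents that add atoms: N-phenylbis(trifluoromethanesulfonimide), O=S(=O)(N(c1ccccc1)S(=O)(=O)C(F)(F)F)C(F)(F)F
Why: Deprotonation of the remaining C8–H gives the only possible (tetrasubstituted) enolate, whose O-sulfonylation to the enol triflate fixes the C8=C9 double bond.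

**Step 7**
Reactants: 11 (E)-3-methylpent-2-en-4-yn-1-ol
Product: 12 (E)-3-methylpenta-2,4-dien-1-ol
Conditions: H2 (1 atm), Pd/CaCO3 poisoned with Pb(OAc)2 (Lindlar catalyst), quinoline, pentane/Et2O, 0 °C
Reagents that add atoms: none
Why: Semihydrogenation of the terminal alkyne over poisoned palladium should stop at the diene and leave the (E)-trisubstituted alkene untouched.

**Step 8**
Reactants: 12 (E)-3-methylpenta-2,4-dien-1-ol; 10 enol triflate
Product: 14 methyl (1S,4aS,8aR)-5-[(3E)-5-hydroxy-3-methylpent-3-en-1-yl]-1,4a,6-trimethyl-1,2,3,4,4a,7,8,8a-octahydronaphthalene-1-carboxylate, via B-alkyl-9-BBN borinate 13 (not isolated)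
Conditions: 9-BBN (2.2 equiv), THF, 0 °C to rt; aq K3PO4; then 10, PdCl2(dppf) (cat.), AsPh3, DMF, 60 °C
Reagents that add atoms: none
Why: 9-BBN first borylates the hydroxyl and then hydroborates the terminal vinyl group anti-Markovnikov, and B-alkyl Suzuki–Miyaura coupling of the primary alkylborane with the enol triflate forms C9–C11 with retention of both alkene geometries; the aqueous base hydrolyses the borinate before the zerovalent palladium catalyst is generated.

**Step 9**
Reactants: 14 hydroxy methyl ester
Product: 15 (1S,4aS,8aR)-5-[(3E)-5-hydroxy-3-methylpent-3-en-1-yl]-1,4a,6-trimethyl-1,2,3,4,4a,7,8,8a-octahydronaphthalene-1-carboxylic acid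
Conditions: NaSEt, DMF, 100 °C; then dilute HCl work-up
Reagents that add atoms: none
Why: SN2 demethylation by thiolate at the methyl carbon cleaves the hindered axial ester where attack at the acyl carbon would fail; the alkenes and the free alcohol are inert.

**Step 10**
Reactants: 15 hydroxy acid
Product: 16 (1S,4aS,8aR)-5-[(3E)-5-acetoxy-3-methylpent-3-en-1-yl]-1,4a,6-trimethyl-1,2,3,4,4a,7,8,8a-octahydronaphthalene-1-carboxylic acid (target)
Conditions: Ac2O, pyridine, DMAP (cat.), CH2Cl2, 0 °C to rt; aqueous work-up
Reagents that add atoms: acetic anhydride, CC(=O)OC(C)=O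
Why: Acylation of the primary allylic alcohol; the hindered acid forms at most a mixed anhydride that is hydrolysed back on aqueous work-up.

**Compound list**

1 | 3-ethoxy-2-methylcyclohex-2-en-1-one | CCOC1=C(C)C(=O)CCC1 | starting material
2 | methyl 5-bromopentanoate | COC(=O)CCCCBr | starting material
3 | methyl 5-bromo-2-(3-ethoxy-1-hydroxy-2-methylcyclohex-2-en-1-yl)pentanoate (lithium alkoxide in the flask, diastereomer mixture) | COC(=O)C(CCCBr)C1(O)CCCC(OCC)=C1C | intermediate (not isolated)
4 | methyl 5-bromo-2-(2-methyl-3-oxocyclohex-1-en-1-yl)pentanoate (racemic) | COC(=O)C(CCCBr)C1=C(C)C(=O)CCC1 | intermediate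
5 | methyl (4aS)-4a-methyl-5-oxo-2,3,4,4a,5,6,7,8-octahydronaphthalene-1-carboxylate | COC(=O)C1=C2CCCC(=O)[C@@]2(C)CCC1 | intermediate
6 | ethylene ketal of 5 | COC(=O)C1=C2CCCC3(OCCO3)[C@@]2(C)CCC1 | intermediate
7 | ethylene ketal of 8 (trans-fused, 1S,4aS,8aR) | C13(OCCO1)CCC[C@H]2[C@@](C)(C(=O)OC)CCC[C@]32C | intermediate (not isolated)
8 | methyl (1S,4aS,8aR)-1,4a-dimethyl-5-oxodecahydronaphthalene-1-carboxylate | O=C1CCC[C@H]2[C@@](C)(C(=O)OC)CCC[C@]12C | intermediate
9 | methyl (1S,4aS,8aR)-1,4a,6-trimethyl-5-oxodecahydronaphthalene-1-carboxylate (C6 epimers) | O=C1C(C)CC[C@H]2[C@@](C)(C(=O)OC)CCC[C@]12C | intermediate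
10 | methyl (1S,4aS,8aR)-1,4a,6-trimethyl-5-(trifluoromethylsulfonyloxy)-1,2,3,4,4a,7,8,8a-octahydronaphthalene-1-carboxylate | FC(F)(F)S(=O)(=O)OC1=C(C)CC[C@H]2[C@@](C)(C(=O)OC)CCC[C@]12C | intermediate
11 | (E)-3-methylpent-2-en-4-yn-1-ol | OC/C=C(\C)C#C | starting material
12 | (E)-3-methylpenta-2,4-dien-1-ol | OC/C=C(\C)C=C | intermediate
13 | 9-[(E)-5-(9-borabicyclo[3.3.1]nonan-9-yloxy)-3-methylpent-3-en-1-yl]-9-borabicyclo[3.3.1]nonane | B1(OC/C=C(\C)CCB2C3CCCC2CCC3)C2CCCC1CCC2 | intermediate (not isolated)
14 | methyl (1S,4aS,8aR)-5-[(3E)-5-hydroxy-3-methylpent-3-en-1-yl]-1,4a,6-trimethyl-1,2,3,4,4a,7,8,8a-octahydronaphthalene-1-carboxylate | OC/C=C(\C)CCC1=C(C)CC[C@H]2[C@@](C)(C(=O)OC)CCC[C@]12C | intermediate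
15 | (1S,4aS,8aR)-5-[(3E)-5-hydroxy-3-methylpent-3-en-1-yl]-1,4a,6-trimethyl-1,2,3,4,4a,7,8,8a-octahydronaphthalene-1-carboxylic acid | OC/C=C(\C)CCC1=C(C)CC[C@H]2[C@@](C)(C(=O)O)CCC[C@]12C | intermediate
16 | (1S,4aS,8aR)-5-[(3E)-5-acetoxy-3-methylpent-3-en-1-yl]-1,4a,6-trimethyl-1,2,3,4,4a,7,8,8a-octahydronaphthalene-1-carboxylic acid | CC(=O)OC/C=C(\C)CCC1=C(C)CC[C@H]2[C@@](C)(C(=O)O)CCC[C@]12C | target

**Step count and risks**

Total steps: 10. Longest linear sequence: 9 (steps 1–6, 8–10); step 7 prepares the side-chain partner.

Steps most likely to fail: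

Step 2 (proposed new method). Enantioselectivity may be eroded by uncatalysed cyclisation of the cesium dienolate at the base surface, and O-alkylation by the ester oxygen may compete. Fallback by known chemistry, a resolution that changes the source of chirality: from compound 4, KOtBu in THF/t-BuOH (ordinary dienolate α-alkylation) would give racemic methyl 4a-methyl-5-oxo-2,3,4,4a,5,6,7,8-octahydronaphthalene-1-carboxylate F1. Ketalisation with (2R,3R)-butane-2,3-diol (p-TsOH, benzene, Dean–Stark) would give two diastereomers, the (4aS) (4R,5R)-4,5-dimethyl-1,3-dioxolane ketal F2 and the (4aR) (4R,5R)-4,5-dimethyl-1,3-dioxolane ketal F3, to be separated by chromatography or crystallisation. F2 would go through the Li/NH3–MeI sequence of step 4 as the C-methylated trans-fused chiral ketal ester F4, whose acidic hydrolysis returns to the route at compound 8.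

Step 8. Oxidative addition and transmetalation may be slow at the tetrasubstituted enol triflate flanked by the quaternary C10, leaving time for protodeboronation or β-hydride loss of the alkylborane and for triflate hydrolysis. Fallback that moves the sp3–sp2 bond formation from C9–C11 to C12–C13: from compound 10, Suzuki–Miyaura coupling with vinylboronic acid pinacol ester (PdCl2(dppf), K3PO4, dioxane/water) would give methyl (1S,4aS,8aR)-5-ethenyl-1,4a,6-trimethyl-1,2,3,4,4a,7,8,8a-octahydronaphthalene-1-carboxylate F5. Selective hydroboration of its terminal vinyl group with 9-BBN would give the B-alkyl-9-borabicyclo[3.3.1]nonane F6. B-alkyl Suzuki–Miyaura coupling of F6 with known (E)-3-iodobut-2-en-1-ol (PdCl2(dppf), AsPh3, Cs2CO3, DMF/water) comes back to the route at compound 14.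

Step 1. The hindered vinylogous ester may undergo proton transfer or retro-aldol reversal instead of net addition, and the bromo ester enolate may self-alkylate to a cyclobutane on warming. Fallback that replaces carbonyl addition by cross-coupling: from compound 1, aqueous HCl hydrolysis would give 2-methylcyclohexane-1,3-dione F7, and Tf2O/pyridine would convert it into 2-methyl-3-oxocyclohex-1-en-1-yl trifluoromethanesulfonate F8. Coupling of F8 with the Reformatsky reagent bromo(5-bromo-1-methoxy-1-oxopentan-2-yl)zinc F9 (from commercial methyl 2,5-dibromopentanoate and zinc dust) under the zerovalent palladium catalyst Pd(PPh3)4 in THF comes back to the route at compound 4.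

**Further compounds**

F1 | step 2 | methyl 4a-methyl-5-oxo-2,3,4,4a,5,6,7,8-octahydronaphthalene-1-carboxylate (racemic) | COC(=O)C1=C2CCCC(=O)C2(C)CCC1
F2 | step 2 | (4aS) (4R,5R)-4,5-dimethyl-1,3-dioxolane ketal of 5 | COC(=O)C1=C2CCCC3(O[C@H](C)[C@@H](C)O3)[C@@]2(C)CCC1
F3 | step 2 | (4aR) (4R,5R)-4,5-dimethyl-1,3-dioxolane ketal (diastereomer set aside) | COC(=O)C1=C2CCCC3(O[C@H](C)[C@@H](C)O3)[C@]2(C)CCC1
F4 | step 2 | (4R,5R)-4,5-dimethyl-1,3-dioxolane ketal of 8 | C13(O[C@H](C)[C@@H](C)O1)CCC[C@H]2[C@@](C)(C(=O)OC)CCC[C@]32C
F5 | step 8 | methyl (1S,4aS,8aR)-5-ethenyl-1,4a,6-trimethyl-1,2,3,4,4a,7,8,8a-octahydronaphthalene-1-carboxylate | C=CC1=C(C)CC[C@H]2[C@@](C)(C(=O)OC)CCC[C@]12C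
F6 | step 8 | B-alkyl-9-borabicyclo[3.3.1]nonane from F5 | B1(CCC2=C(C)CC[C@H]3[C@@](C)(C(=O)OC)CCC[C@]23C)C2CCCC1CCC2
F7 | step 1 | 2-methylcyclohexane-1,3-dione | CC1C(=O)CCCC1=O
F8 | step 1 | 2-methyl-3-oxocyclohex-1-en-1-yl trifluoromethanesulfonate | CC1=C(OS(=O)(=O)C(F)(F)F)CCCC1=O
F9 | step 1 | bromo(5-bromo-1-methoxy-1-oxopentan-2-yl)zinc | COC(=O)C(CCCBr)[Zn]Br
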